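**Retrosynthetic overview**
1. The target is a bornane (bicyclo[2.2.1]heptane: C1 quaternary bridgehead with Me, C4 bridgehead, C7 = CMe2) joined to a formyl/isovaleryl phloroglucinol through C2–O (endo) and C6–CH2 (endo) in a seven-membered oxepine. The aryl CHO (C6'), the aryl isovaleryl (C4') and the benzylic C=O are removed first, with the two phenols kept apart as OH and OMe.
2. Oxepine: the aryl C1'–O bond comes from intramolecular SNAr of the C2 alkoxide on an ortho-fluoroaryl ketone. The aryl C2'–C(=O) bond comes from addition of 2-fluoro-4,6-dimethoxyphenyllithium to the γ-lactone that links C6 to C2.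
3. γ-Lactone: iodolactonisation of the C6 endo carboxylic acid onto C2=C3 of a bornene, then deiodination. The endo acyl carbon thereby passes its face on to the C2–O bond and later becomes the benzylic CH2.
4. Bornene: C1, C4 and C6 of the bicyclo[2.2.1] unit are the ortho, endo Diels–Alder pattern of 1,5,5-trimethylcyclopentadiene (C1–C4 and C7) and trifluoroethyl acrylate (C5, C6, acyl carbon). Bonds C1–C6 and C4–C5 form under a chiral oxazaborolidinium.
5. Ring order: cyclopentadiene (from 2,2-dimethylcyclopentanone) → six-membered ring of the norbornene → temporary γ-lactone → oxepine; the arene is bought.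

Key step: step 4

Assumption: the sense of induction is taken from the α-C–H···O binding model of acrylates on the (S)-diphenylprolinol-derived oxazaborolidinium (open Si face at the acrylate α-carbon); should it prove the reverse, the (R)-catalyst is used and nothing else changes.

Locants: bornane numbering is used in the text (C1 Me-bearing bridgehead, C2 C–O, C3, C4 bridgehead CH, C5, C6 carbon bearing the acyl/benzylic carbon, C7 CMe2). Arene carbons are C1' (ring O), C2' (benzylic C), C3' (OH), C4' (isovaleryl), C5' (OH), C6' (CHO).

**Step 1**
Reactants: 1 2,2-dimethylcyclopentanone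
Product: 2 5,5-dimethylcyclopent-2-en-1-one
Conditions: IBX (2 equiv), DMSO/toluene, 70 °C
Reagents that add atoms: none
Why: IBX dehydrogenation of a ketone can engage only the single enolisable α-CH2, because the other α-carbon is quaternary, so one enone should form.

**Step 2**
Reactants: 2 5,5-dimethylcyclopent-2-en-1-one
Product: 3 1,5,5-trimethylcyclopent-2-en-1-ol (racemic, used crude)
Conditions: MeLi (1.2 equiv), Et2O, −78 → 0 °C; H2O
Reagents that add atoms: methyllithium [Li]C
Why: 1,2-addition of the hard organolithium to the enone carbonyl gives the tertiary allylic alcohol, whose racemic carbinol centre is destroyed in the next step.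

**Step 3**
Reactants: 3 1,5,5-trimethylcyclopent-2-en-1-ol
Product: 4 1,5,5-trimethylcyclopenta-1,3-diene
Conditions: p-TsOH·H2O (cat.), pentane, 4 Å MS, 0 °C → rt; distil
Reagents that add atoms: none
Why: acid-catalysed E1 dehydration through the allylic cation, which loses a proton from the ring CH2 to give the endocyclic conjugated diene as the thermodynamic isomer, and the quaternary C5 rules out 1,5-hydrogen shifts.

**Step 4**
Reactants: 4 1,5,5-trimethylcyclopenta-1,3-diene; 5 2,2,2-trifluoroethyl acrylate (1.5 equiv)
Product: 6 2,2,2-trifluoroethyl (1R,2R,4R)-1,7,7-trimethylbicyclo[2.2.1]hept-5-ene-2-carboxylate (born-2-ene-6-endo-carboxylate in bornane numbering)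
Conditions: (S)-o-tolyl-CBS-oxazaborolidine (15 mol%), Tf2NH (12 mol%), CH2Cl2, −20 °C → rt
Reagents that add atoms: none
Why: The N-protonated oxazaborolidinium binds the acrylate carbonyl anti to the trifluoroethoxy group, lowers its LUMO and covers one face of the s-trans C=C with an aryl group, so the diene adds in a concerted, asynchronous [4π+2π] cycloaddition; the closest known reaction type is the oxazaborolidinium-catalysed Diels–Alder of acrylates with substituted cyclopentadienes. The six-membered carbocycle C1–C2=C3–C4–C5–C6 is closed intermolecularly by suprafacial formation of both σ-bonds (C4–C5 leading, C1–C6 lagging), which turns the cyclopentadiene into the bicyclo[2.2.1]heptene. The required ortho regiochemistry follows from the larger HOMO coefficient at the unsubstituted diene terminus C4, which pairs with the acrylate β-carbon, so the α-carbon bonds to the methyl-bearing C1. C6 is set endo by secondary orbital overlap and by the syn methyl group on C7, which would clash with an exo acyl group. The absolute configuration of C1, C4 and C6 together is set by the catalyst, which should leave the Si face of the acrylate α-carbon open. The diene is a single isomer with two equivalent faces, so the step needs only these three selectivities, secured by the 1-methyl group, the endo preference and the catalyst.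

**Step 5**
Reactants: 6 trifluoroethyl ester
Product: 7 (1R,2R,4R)-1,7,7-trimethylbicyclo[2.2.1]hept-5-ene-2-carboxylic acid
Conditions: LiOH·H2O, THF/H2O, 0 °C → rt; 1 M HCl
Reagents that add atoms: lithium hydroxide [Li+].[OH-]
Why: saponification of the activated trifluoroethyl ester should be much faster than enolisation at C6, so the endo configuration is kept.

**Step 6**
Reactants: 7 bornene endo acid
Product: 8 3-exo-iodobornane-6-endo-carboxylic acid 2-endo-lactone (γ-lactone C6–C(=O)–O–C2)
Conditions: I2, KI, NaHCO3, THF/H2O, rt, dark
Reagents that add atoms: iodine II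
Why: iodolactonisation, in which the reversibly formed exo iodonium on C2=C3 is opened anti by the endo carboxylate at C2 in a 5-exo closure, the only carbon it can reach, so the new C2–O bond is endo and the C3 iodine exo.

**Step 7**
Reactants: 8 iodolactone
Product: 9 bornane-6-endo-carboxylic acid 2-endo-lactone
Conditions: Bu3SnH (1.3 equiv), AIBN (cat.), toluene, 80 °C
Reagents that add atoms: none
Why: radical chain dehalogenation, in which the secondary C3 radical takes hydrogen from the stannane without touching the lactone and C3 becomes a CH2 group with no stereocentre at stake.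

**Step 8**
Reactants: 10 1-fluoro-3,5-dimethoxybenzene
Product: 11 2-bromo-1-fluoro-3,5-dimethoxybenzene
Conditions: NBS (1.0 equiv), MeCN, 0 °C → rt
Reagents that add atoms: N-bromosuccinimide O=C1CCC(=O)N1Br
Why: electrophilic aromatic bromination should go para to one methoxy group and next to the small fluorine rather than into the crowded position between the two methoxy groups, and any 4-bromo isomer is removed by chromatography.

**Step 9**
Reactants: 11 2-bromo-1-fluoro-3,5-dimethoxybenzene (1.4 equiv); 9 lactone
Product: 13 (2-fluoro-4,6-dimethoxyphenyl) 2-endo-hydroxybornan-6-endo-yl ketone (may rest as its lactol), via 2-fluoro-4,6-dimethoxyphenyllithium 12 (not isolated)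
Conditions: n-BuLi (1.35 equiv), THF, −78 °C, 20 min; add 9, −78 °C; AcOH quench at −78 °C
Reagents that add atoms: none
Why: bromine–lithium exchange gives the ortho-fluoroaryllithium, which is kept at −78 °C to prevent LiF loss to a benzyne, and its acyl substitution at the γ-lactone stops at the lithium lactolate, so one aryl group is delivered and C2 and C6 are untouched.

**Step 10**
Reactants: 13 hydroxy ketone
Product: 14 3',5'-dimethoxy benzoxepinone (C1'–O–C2 endo, C2'–C(=O)–C6 endo)
Conditions: t-BuOK (1.2 equiv), THF, 0 → 50 °C
Reagents that add atoms: none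
Why: intramolecular SNAr (addition–elimination), in which the C2 alkoxide, released from the lactolate and held endo beside the endo aroyl group, attacks the C–F carbon ortho to the ketone while both methoxy groups sit meta to it, and the seven-membered ring can close only cis, so a C6 epimer formed by enolisation is returned through the enolate.

**Step 11**
Reactants: 14 dimethoxy benzoxepinone
Product: 15 3'-hydroxy-5'-methoxy benzoxepinone
Conditions: BCl3 (1.2 equiv), CH2Cl2, −78 → 0 °C; H2O
Reagents that add atoms: none
Why: chelation-controlled ether cleavage, in which BCl3 bridges the ketone oxygen and the ortho methoxy oxygen and chloride attacks the methyl group by SN2, whereas the para methoxy group is not chelated and the other ortho oxygen carries a neopentyl-type endo-bornyl carbon that resists both SN2 attack and ionisation.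

**Step 12**
Reactants: 15 ortho-hydroxyaryl ketone
Product: 16 3'-hydroxy-5'-methoxy benzoxepine (benzylic CH2)
Conditions: Et3SiH (4 equiv), TFA, CH2Cl2, 0 °C → rt
Reagents that add atoms: none
Why: ionic hydrogenation of an electron-rich ortho-hydroxyaryl ketone (hydride transfer, loss of water to the oxygen-stabilised benzylic cation, second hydride transfer) gives the CH2 group, and C6 keeps its configuration because the ring fusion can only be cis.

**Step 13**
Reactants: 16 phenol; 17 isovaleryl chloride (1.2 equiv)
Product: 18 4'-isovaleryl-3'-hydroxy-5'-methoxy benzoxepine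
Conditions: BCl3 (1.1 equiv), CH2Cl2, 0 °C; then 17, 0 °C → rt; 1 M HCl
Reagents that add atoms: isovaleryl chloride CC(C)CC(Cl)=O
Why: boron-directed ortho-acylation of a phenol, in which the aryloxydichloroborane binds the acid chloride and delivers the acyl carbon through a six-membered transition state to the only free ortho position C4', the product being held as the boron chelate of the ortho-hydroxy ketone.

**Step 14**
Reactants: 18 acyl phenol
Product: 19 6'-formyl-4'-isovaleryl-3'-hydroxy-5'-methoxy benzoxepine
Conditions: Cl2CHOMe (2 equiv), TiCl4 (3 equiv), CH2Cl2, −20 → 0 °C; H2O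
Reagents that add atoms: dichloromethyl methyl ether COC(Cl)Cl; water O
Why: Rieche formylation must enter at C6', the only unsubstituted ring carbon, which is para to the free phenol and ortho to two ether oxygens, and hydrolysis of the α-chloro ether gives the aldehyde.

**Step 15**
Reactants: 19 methyl ether
Product: 20 target CNP0246493.1
Conditions: BCl3 (2.5 equiv), CH2Cl2, −78 → 0 °C; H2O
Reagents that add atoms: none
Why: chelation-controlled demethylation, in which BCl3 bridged between the formyl oxygen and the C5' methoxy oxygen lets chloride cleave the methyl group by SN2, while the endo-bornyl ether, which can neither ionise with assistance nor be attacked from the rear, should survive.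

**Compound list**
1 | 2,2-dimethylcyclopentanone | CC1(C)CCCC1=O | starting material
2 | 5,5-dimethylcyclopent-2-en-1-one | CC1(C)CC=CC1=O | intermediate
3 | 1,5,5-trimethylcyclopent-2-en-1-ol (racemic) | CC1(O)C=CCC1(C)C | intermediate
4 | 1,5,5-trimethylcyclopenta-1,3-diene | CC1=CC=CC1(C)C | intermediate
5 | 2,2,2-trifluoroethyl acrylate | C=CC(=O)OCC(F)(F)F | starting material
6 | 2,2,2-trifluoroethyl (1R,2R,4R)-1,7,7-trimethylbicyclo[2.2.1]hept-5-ene-2-carboxylate | O=C(OCC(F)(F)F)[C@@H]1C[C@@H]2C=C[C@@]1(C)C2(C)C | intermediate
7 | (1R,2R,4R)-1,7,7-trimethylbicyclo[2.2.1]hept-5-ene-2-carboxylic acid | O=C(O)[C@@H]1C[C@@H]2C=C[C@@]1(C)C2(C)C | intermediate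
8 | 3-exo-iodobornane-6-endo-carboxylic acid 2-endo-lactone | O=C2[C@@H]1C[C@@H]3[C@@H](I)[C@H](O2)[C@@]1(C)C3(C)C | intermediate
9 | bornane-6-endo-carboxylic acid 2-endo-lactone | O=C2[C@@H]1C[C@@H]3C[C@H](O2)[C@@]1(C)C3(C)C | intermediate
10 | 1-fluoro-3,5-dimethoxybenzene | COc1cc(F)cc(OC)c1 | starting material
11 | 2-bromo-1-fluoro-3,5-dimethoxybenzene | COc1cc(F)c(Br)c(OC)c1 | intermediate
12 | 2-fluoro-4,6-dimethoxyphenyllithium | COc1cc(F)c([Li])c(OC)c1 | intermediate
13 | (2-fluoro-4,6-dimethoxyphenyl) 2-endo-hydroxybornan-6-endo-yl ketone | COc1cc(OC)c(c(F)c1)C(=O)[C@@H]1C[C@@H]2C[C@H](O)[C@@]1(C)C2(C)C | intermediate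
14 | 3',5'-dimethoxy benzoxepinone (C1'–O–C2, C2'–C(=O)–C6, both endo) | COc1cc2c(c(OC)c1)C(=O)[C@@H]1C[C@@H]3C[C@H](O2)[C@@]1(C)C3(C)C | intermediate
15 | 3'-hydroxy-5'-methoxy benzoxepinone | COc1cc2c(c(O)c1)C(=O)[C@@H]1C[C@@H]3C[C@H](O2)[C@@]1(C)C3(C)C | intermediate
16 | 3'-hydroxy-5'-methoxy benzoxepine | COc1cc2c(c(O)c1)C[C@@H]1C[C@@H]3C[C@H](O2)[C@@]1(C)C3(C)C | intermediate
17 | isovaleryl chloride | CC(C)CC(Cl)=O | starting material
18 | 4'-isovaleryl-3'-hydroxy-5'-methoxy benzoxepine | COc1cc2c(c(O)c1C(=O)CC(C)C)C[C@@H]1C[C@@H]3C[C@H](O2)[C@@]1(C)C3(C)C | intermediate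
19 | 6'-formyl-4'-isovaleryl-3'-hydroxy-5'-methoxy benzoxepine | COc1c(C=O)c2c(c(O)c1C(=O)CC(C)C)C[C@@H]1C[C@@H]3C[C@H](O2)[C@@]1(C)C3(C)C | intermediate
20 | CNP0246493.1 | CC(C)CC(=O)c1c(O)c(C=O)c2c(c1O)C[C@@H]1C[C@@H]3C[C@H](O2)[C@@]1(C)C3(C)C | target

Total step count: 15. Longest linear sequence: 14 steps (1 → 20 through steps 1–7 and 9–15); the arene branch (step 8) joins at step 9.

**Steps most likely to fail**

Step 4. The diene is substituted at C1 and on both faces at C5, so cycloaddition may be slower than acid-induced oligomerisation of the diene, and face selection by the catalyst may be incomplete. The fallback replaces catalyst control by auxiliary control. It sets out from diene 4: an Et2AlCl-promoted Diels–Alder reaction with commercial (S)-3-acryloyl-4-benzyloxazolidin-2-one (CH2Cl2, −78 → −40 °C) should give the imide (4S)-4-benzyl-3-[(1R,2R,4R)-1,7,7-trimethylbicyclo[2.2.1]hept-5-ene-2-carbonyl]oxazolidin-2-one F1, because the benzyl group shields the Re face of the chelated s-cis imide. Minor diastereomers are removed by crystallisation, and LiOH/H2O2 (THF/H2O, 0 °C) cleaves the imide to acid 7, where the route is rejoined; step 5 then drops out.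

Step 9. Loss of LiF from the ortho-fluoroaryllithium may outrun its addition to the hindered lactone carbonyl, leaving unreacted lactone. The fallback uses a more electrophilic carbonyl and a thermally stable aryl metal. It sets out from lactone 9: DIBAL-H (CH2Cl2, −78 °C) should give the lactol 2-endo-hydroxybornane-6-endo-carbaldehyde hemiacetal F2. The Grignard reagent 2-fluoro-4,6-dimethoxyphenylmagnesium chloride F3, made from bromide 11 with i-PrMgCl·LiCl (THF, −15 °C), adds to the open hydroxy aldehyde form of the lactol (2.5 equiv, 0 °C → rt) to give the benzylic diol (2-fluoro-4,6-dimethoxyphenyl)(2-endo-hydroxybornan-6-endo-yl)methanol F4 as both carbinol epimers. MnO2 (CH2Cl2, rt) oxidises only the benzylic alcohol and returns hydroxy ketone 13.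

Step 13. Acylation may go to the para position C6', or stop at the O-acyl stage, instead of following the boron-directed ortho delivery. The fallback builds the ketone from an ortho-specific formylation. It sets out from phenol 16: MgCl2/Et3N/paraformaldehyde (MeCN, reflux), which reacts only ortho to the magnesium phenoxide, should give the salicylaldehyde 4'-formyl-3'-hydroxy-5'-methoxy benzoxepine F5. Isobutylmagnesium bromide (2.5 equiv, THF, 0 °C) then gives the carbinol 4'-(1-hydroxy-3-methylbutyl)-3'-hydroxy-5'-methoxy benzoxepine F6, and MnO2 (CH2Cl2, rt) oxidises the benzylic alcohol to ketone 18, where the route is rejoined.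

**Further compounds**
F1 | step 4 | (4S)-4-benzyl-3-[(1R,2R,4R)-1,7,7-trimethylbicyclo[2.2.1]hept-5-ene-2-carbonyl]oxazolidin-2-one | O=C([C@@H]1C[C@@H]2C=C[C@@]1(C)C2(C)C)N1[C@@H](Cc2ccccc2)COC1=O
F2 | step 9 | lactol of 2-endo-hydroxybornane-6-endo-carbaldehyde (anomer mixture) | OC2[C@@H]1C[C@@H]3C[C@H](O2)[C@@]1(C)C3(C)C
F3 | step 9 | 2-fluoro-4,6-dimethoxyphenylmagnesium chloride | COc1cc(F)c([Mg]Cl)c(OC)c1
F4 | step 9 | (2-fluoro-4,6-dimethoxyphenyl)(2-endo-hydroxybornan-6-endo-yl)methanol (carbinol epimers) | COc1cc(OC)c(c(F)c1)C(O)[C@@H]1C[C@@H]2C[C@H](O)[C@@]1(C)C2(C)C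
F5 | step 13 | 4'-formyl-3'-hydroxy-5'-methoxy benzoxepine | COc1cc2c(c(O)c1C=O)C[C@@H]1C[C@@H]3C[C@H](O2)[C@@]1(C)C3(C)C
F6 | step 13 | 4'-(1-hydroxy-3-methylbutyl)-3'-hydroxy-5'-methoxy benzoxepine (carbinol epimers) | COc1cc2c(c(O)c1C(O)CC(C)C)C[C@@H]1C[C@@H]3C[C@H](O2)[C@@]1(C)C3(C)C
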